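**Plan**

- Retrosynthesis: the two sulfate S–O bonds and the three O–benzyl bonds are cut last. Ring C is then cut in one operation at O1–C8a, C4–C4a and O1–C2, leaving 3,5-bis(benzyloxy)benzyne and a 2-(benzyloxy)-3-chloro-3-arylacrylic acid that already holds C2, C3, C4 and ring B.
- Enabling feature: ring A carries O1 (at C8a) and the C4 carbonyl (at C4a) on adjacent carbons, and C4a is flanked by the C5 oxygen. A 3-alkoxyaryne gives exactly this pattern when an oxygen nucleophile adds at its remote carbon and an acyl group is delivered to the near one.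
- Forward order: rings A and B are bought (3,5-bis(benzyloxy)phenol, 3,4-dihydroxybenzaldehyde). The aryne precursor takes three steps and the acid five (ketal, aldol, oxidation, deoxychlorination, saponification). Ring C closes in step 9.
- End game: ketal hydrolysis frees only the catechol, which is bis-sulfated; hydrogenolysis then uncovers the 3-, 5- and 7-hydroxyls.
- Stereochemistry: the target has no stereocentre. The aldol stereocentres are erased in steps 6 and 7, and the chloroalkene geometry is erased in the ring closure.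

Key step: step 9

Assumption: the target is taken as the free bis(hydrogen sulfate) as drawn; it is released from its disodium salt only in the last operation and kept cold, because aryl hydrogen sulfates hydrolyse under their own acidity.

**Route**

Step 1
Reactants: 1 3,5-bis(benzyloxy)phenol
Product: 2 3,5-bis(benzyloxy)phenyl N-isopropylcarbamate
Conditions: iPrNCO, Et3N (cat.), CH2Cl2, rt
Reagents that add atoms: isopropyl isocyanate, CC(C)N=C=O
Why: Amine-catalysed addition of a phenol to an isocyanate (carbamoylation) is general and installs the N-isopropyl carbamate that directs the metalation in step 2 and leaves under mild base in step 3.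

Step 2
Reactants: 2 3,5-bis(benzyloxy)phenyl N-isopropylcarbamate
Product: 6 3,5-bis(benzyloxy)-2-(trimethylsilyl)phenyl N-isopropylcarbamate, via N-TBS carbamate 3 (not isolated), via ortho-lithiated N-TBS carbamate 4 (not isolated), via N-TBS 2-trimethylsilyl carbamate 5 (not isolated)
Conditions: TBSOTf, TMEDA, Et2O, 0 °C to rt; n-BuLi, TMEDA, −78 °C; TMSCl, −78 °C to rt; aq NaHSO4
Reagents that add atoms: chlorotrimethylsilane, C[Si](C)(C)Cl; tert-butyldimethylsilyl trifluoromethanesulfonate, CC(C)(C)[Si](C)(C)OS(=O)(=O)C(F)(F)F (its silyl group is carried only in 3 to 5); n-butyllithium, [Li]CCCC (its lithium is held only in 4)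
Why: Directed ortho-metalation of an aryl carbamate: after in situ N-silylation the carbamate directs n-BuLi/TMEDA to the position between it and a benzyloxy group (the two such positions are equivalent by symmetry and activated by both oxygens), lithiation at −78 °C should outrun benzylic deprotonation of the benzyl ethers, and TMSCl traps the aryllithium before acidic work-up removes the N-silyl group.

Step 3
Reactants: 6 3,5-bis(benzyloxy)-2-(trimethylsilyl)phenyl N-isopropylcarbamate
Product: 8 3,5-bis(benzyloxy)-2-(trimethylsilyl)phenyl trifluoromethanesulfonate, via 3,5-bis(benzyloxy)-2-(trimethylsilyl)phenol 7 (not isolated)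
Conditions: DBU, Et2NH, MeCN, 40 °C; then PhNTf2, rt
Reagents that add atoms: N-phenylbis(trifluoromethanesulfonimide), O=S(=O)(N(c1ccccc1)S(=O)(=O)C(F)(F)F)C(F)(F)F
Why: Base-induced E1cB cleavage of the N–H carbamate releases the phenoxide and isopropyl isocyanate, which Et2NH scavenges as a urea, and O-triflation with PhNTf2 in the same flask avoids isolating the protodesilylation-prone ortho-silyl phenol.

Step 4
Reactants: 9 3,4-dihydroxybenzaldehyde
Product: 10 2,2-diphenyl-1,3-benzodioxole-5-carbaldehyde
Conditions: Ph2CCl2, Ph2O, 175 °C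
Reagents that add atoms: dichlorodiphenylmethane, ClC(Cl)(c1ccccc1)c1ccccc1
Why: Thermal ketalisation of a catechol with a geminal dichloride (two O-alkylations with loss of HCl) is the standard entry to diphenylmethylene ketals and leaves the formyl group untouched.

Step 5
Reactants: 10 2,2-diphenyl-1,3-benzodioxole-5-carbaldehyde; 11 methyl 2-(benzyloxy)acetate
Product: 13 methyl 2-(benzyloxy)-3-(2,2-diphenyl-1,3-benzodioxol-5-yl)-3-hydroxypropanoate, via lithium enolate of methyl 2-(benzyloxy)acetate 12 (not isolated)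
Conditions: LiN(iPr)2, 11, THF, −78 °C; then 10; AcOH quench at −78 °C
Reagents that add atoms: lithium diisopropylamide, CC(C)N([Li])C(C)C (its lithium is held only in 12)
Why: Aldol addition of a preformed, chelated lithium glycolate ester enolate to a non-enolisable aryl aldehyde is reliable at −78 °C; the two new stereocentres arise deliberately uncontrolled as a syn/anti mixture of racemates, since both are destroyed in steps 6 and 7.

Step 6
Reactants: 13 methyl 2-(benzyloxy)-3-(2,2-diphenyl-1,3-benzodioxol-5-yl)-3-hydroxypropanoate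
Product: 14 methyl 2-(benzyloxy)-3-(2,2-diphenyl-1,3-benzodioxol-5-yl)-3-oxopropanoate
Conditions: Dess–Martin periodinane, CH2Cl2, 0 °C to rt
Reagents that add atoms: none
Why: Dess–Martin oxidation converts the benzylic secondary alcohol into the ketone under near-neutral conditions that the ketal, the benzyl ether and the epimerisable α-alkoxy β-keto ester tolerate.

Step 7
Reactants: 14 methyl 2-(benzyloxy)-3-(2,2-diphenyl-1,3-benzodioxol-5-yl)-3-oxopropanoate
Product: 15 methyl (E)-2-(benzyloxy)-3-chloro-3-(2,2-diphenyl-1,3-benzodioxol-5-yl)acrylate (the Z isomer, if it accompanies it, is carried along)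
Conditions: Ph3PCl2, Et3N, MeCN, 0 to 60 °C
Reagents that add atoms: dichlorotriphenylphosphorane, ClP(Cl)(c1ccccc1)(c1ccccc1)c1ccccc1
Why: Deoxychlorination of a β-keto ester through its enol phosphonium salt (Et3N forms the enolate, oxygen bonds to phosphorus, chloride adds at the β-carbon and Ph3PO is expelled) is an established route from β-dicarbonyl compounds to β-chloro enoates, the buffered medium protects the ketal, and the alkene geometry is of no consequence.

Step 8
Reactants: 15 methyl (E)-2-(benzyloxy)-3-chloro-3-(2,2-diphenyl-1,3-benzodioxol-5-yl)acrylate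
Product: 16 (E)-2-(benzyloxy)-3-chloro-3-(2,2-diphenyl-1,3-benzodioxol-5-yl)acrylic acid
Conditions: LiOH, THF/MeOH/H2O, rt; 1 M HCl to pH 3, 0 °C
Reagents that add atoms: lithium hydroxide, [Li+].[OH-]
Why: Saponification of the methyl ester; hydroxide should attack the ester carbonyl rather than the β-carbon, which is deactivated by the α-benzyloxy and β-aryl donors and then by the carboxylate, and brief cold acidification leaves the ketal intact.

Step 9
Reactants: 8 3,5-bis(benzyloxy)-2-(trimethylsilyl)phenyl trifluoromethanesulfonate; 16 (E)-2-(benzyloxy)-3-chloro-3-(2,2-diphenyl-1,3-benzodioxol-5-yl)acrylic acid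
Product: 19 3,5,7-tris(benzyloxy)-2-(2,2-diphenyl-1,3-benzodioxol-5-yl)-4H-chromen-4-one, via 3,5-bis(benzyloxy)benzyne 17 (not isolated), via cesium phenoxide of the ortho-acyl chlorovinyl ketone 18 (not isolated)
Conditions: CsF (4 equiv), 8 (1.5 equiv), THF, 125 °C, sealed tube
Reagents that add atoms: none
Why: Proposed new method: fluoride removes the silyl group of 8 and triflate leaves to give aryne 17; the cesium carboxylate of 16 adds through oxygen at the aryne carbon remote from the flanking benzyloxy group (O1–C8a), the aryl anion so placed ortho to that benzyloxy group attacks the adjacent ester carbonyl through a four-membered transition state (C4–C4a), and ring opening releases the ortho-acyl phenoxide 18. The phenoxide then adds to the chlorine-bearing β-carbon and the resulting enolate expels chloride (O1–C2), a net vinylic substitution that closes ring C as a 6-endo-trig addition followed by elimination. The closest known reaction type is the fluoride-mediated insertion of arynes into the C–O bond of carboxylic acids to give ortho-hydroxyaryl ketones, including its one-pot extension to chromanones and flavones when an unsaturated acid lets the phenoxide close by conjugate addition; what is untested is closure by addition–elimination on a tetrasubstituted α-alkoxy-β-chloro enone. No stereocentre is formed, and because the closure passes through a freely rotating enolate either geometry of the chloroalkene should converge on 19. The selectivity required is regiochemical: oxygen must bond to the aryne carbon meta to the flanking benzyloxy group, which the inductive pull of that C–O bond on the neighbouring aryne carbon (aryne distortion and stabilisation of the developing ortho carbanion) should secure, the second benzyloxy group being too remote to oppose it.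

Step 10
Reactants: 19 3,5,7-tris(benzyloxy)-2-(2,2-diphenyl-1,3-benzodioxol-5-yl)-4H-chromen-4-one
Product: 20 3,5,7-tris(benzyloxy)-2-(3,4-dihydroxyphenyl)-4H-chromen-4-one
Conditions: AcOH/H2O (4:1), 100 °C
Reagents that add atoms: none
Why: Acid-catalysed hydrolysis of the diphenylmethylene ketal, which ionises readily to a diaryl-stabilised oxocarbenium ion in hot aqueous acetic acid, whereas the aryl benzyl ethers have no such pathway and should remain.

Step 11
Reactants: 20 3,5,7-tris(benzyloxy)-2-(3,4-dihydroxyphenyl)-4H-chromen-4-one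
Product: 22 disodium 4-[3,5,7-tris(benzyloxy)-4-oxo-4H-chromen-2-yl]-1,2-phenylene bis(sulfate), via bis(pyridinium) bis(sulfate) 21 (not isolated)
Conditions: SO3·pyridine (10 equiv), pyridine, 50 °C; aq NaHCO3, 0 °C
Reagents that add atoms: sulfur trioxide pyridine complex, O=S(=O)([O-])[n+]1ccccc1; sodium hydrogen carbonate, [Na+].OC([O-])=O
Why: Phenol O-sulfation with the SO3·pyridine complex: only the two catechol hydroxyls are free, excess reagent with gentle heating is meant to force the second sulfation next to the first sulfate anion, and exchange to the sodium salt removes pyridine, which would slow the hydrogenolysis.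

Step 12
Reactants: 22 disodium 4-[3,5,7-tris(benzyloxy)-4-oxo-4H-chromen-2-yl]-1,2-phenylene bis(sulfate)
Product: 24 4-(3,5,7-trihydroxy-4-oxo-4H-chromen-2-yl)-1,2-phenylene bis(hydrogen sulfate) (target), via disodium quercetin 3',4'-bis(sulfate) 23 (not isolated)
Conditions: H2 (1 atm), Pd/C, THF/MeOH/H2O, rt; filter; aq HCl (2 equiv), 0 °C; Sephadex LH-20 (MeOH)
Reagents that add atoms: none
Why: Catalytic hydrogenolysis of the three benzyl ethers over Pd/C should leave the aryl sulfate monoester salts and the tetrasubstituted enolic C2=C3 bond untouched at atmospheric pressure, and stoichiometric cold HCl then protonates the bis-sulfate.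

**Compound list**

1 | 3,5-bis(benzyloxy)phenol | Oc1cc(OCc2ccccc2)cc(OCc2ccccc2)c1 | starting material
2 | 3,5-bis(benzyloxy)phenyl N-isopropylcarbamate | CC(C)NC(=O)Oc1cc(OCc2ccccc2)cc(OCc2ccccc2)c1 | intermediate
3 | 3,5-bis(benzyloxy)phenyl N-(tert-butyldimethylsilyl)-N-isopropylcarbamate | CC(C)N([Si](C)(C)C(C)(C)C)C(=O)Oc1cc(OCc2ccccc2)cc(OCc2ccccc2)c1 | intermediate
4 | 3,5-bis(benzyloxy)-2-lithiophenyl N-(tert-butyldimethylsilyl)-N-isopropylcarbamate | CC(C)N([Si](C)(C)C(C)(C)C)C(=O)Oc1cc(OCc2ccccc2)cc(OCc2ccccc2)c1[Li] | intermediate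
5 | 3,5-bis(benzyloxy)-2-(trimethylsilyl)phenyl N-(tert-butyldimethylsilyl)-N-isopropylcarbamate | CC(C)N([Si](C)(C)C(C)(C)C)C(=O)Oc1cc(OCc2ccccc2)cc(OCc2ccccc2)c1[Si](C)(C)C | intermediate
6 | 3,5-bis(benzyloxy)-2-(trimethylsilyl)phenyl N-isopropylcarbamate | CC(C)NC(=O)Oc1cc(OCc2ccccc2)cc(OCc2ccccc2)c1[Si](C)(C)C | intermediate
7 | 3,5-bis(benzyloxy)-2-(trimethylsilyl)phenol (present as its phenoxide) | C[Si](C)(C)c1c(O)cc(OCc2ccccc2)cc1OCc1ccccc1 | intermediate
8 | 3,5-bis(benzyloxy)-2-(trimethylsilyl)phenyl trifluoromethanesulfonate | C[Si](C)(C)c1c(OS(=O)(=O)C(F)(F)F)cc(OCc2ccccc2)cc1OCc1ccccc1 | intermediate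
9 | 3,4-dihydroxybenzaldehyde | O=Cc1ccc(O)c(O)c1 | starting material
10 | 2,2-diphenyl-1,3-benzodioxole-5-carbaldehyde | O=Cc1ccc2OC(c3ccccc3)(c3ccccc3)Oc2c1 | intermediate
11 | methyl 2-(benzyloxy)acetate | COC(=O)COCc1ccccc1 | starting material
12 | chelated lithium enolate of methyl 2-(benzyloxy)acetate | [Li]O/C(OC)=C\OCc1ccccc1 | intermediate
13 | methyl 2-(benzyloxy)-3-(2,2-diphenyl-1,3-benzodioxol-5-yl)-3-hydroxypropanoate (syn/anti mixture, racemic, no configuration assigned) | COC(=O)C(OCc1ccccc1)C(O)c1ccc2OC(c3ccccc3)(c3ccccc3)Oc2c1 | intermediate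
14 | methyl 2-(benzyloxy)-3-(2,2-diphenyl-1,3-benzodioxol-5-yl)-3-oxopropanoate (racemic) | COC(=O)C(OCc1ccccc1)C(=O)c1ccc2OC(c3ccccc3)(c3ccccc3)Oc2c1 | intermediate
15 | methyl (E)-2-(benzyloxy)-3-chloro-3-(2,2-diphenyl-1,3-benzodioxol-5-yl)acrylate | COC(=O)/C(OCc1ccccc1)=C(\Cl)c1ccc2OC(c3ccccc3)(c3ccccc3)Oc2c1 | intermediate
16 | (E)-2-(benzyloxy)-3-chloro-3-(2,2-diphenyl-1,3-benzodioxol-5-yl)acrylic acid | OC(=O)/C(OCc1ccccc1)=C(\Cl)c1ccc2OC(c3ccccc3)(c3ccccc3)Oc2c1 | intermediate
17 | 3,5-bis(benzyloxy)benzyne | C1(OCc2ccccc2)=CC(OCc2ccccc2)=CC#C1 | intermediate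
18 | cesium 3,5-bis(benzyloxy)-2-[(E)-2-(benzyloxy)-3-chloro-3-(2,2-diphenyl-1,3-benzodioxol-5-yl)acryloyl]phenoxide | O=C(/C(OCc1ccccc1)=C(\Cl)c1ccc2OC(c3ccccc3)(c3ccccc3)Oc2c1)c1c([O-])cc(OCc2ccccc2)cc1OCc1ccccc1.[Cs+] | intermediate
19 | 3,5,7-tris(benzyloxy)-2-(2,2-diphenyl-1,3-benzodioxol-5-yl)-4H-chromen-4-one | O=c1c(OCc2ccccc2)c(-c2ccc3OC(c4ccccc4)(c4ccccc4)Oc3c2)oc2cc(OCc3ccccc3)cc(OCc3ccccc3)c12 | intermediate
20 | 3,5,7-tris(benzyloxy)-2-(3,4-dihydroxyphenyl)-4H-chromen-4-one | O=c1c(OCc2ccccc2)c(-c2ccc(O)c(O)c2)oc2cc(OCc3ccccc3)cc(OCc3ccccc3)c12 | intermediate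
21 | bis(pyridinium) 4-[3,5,7-tris(benzyloxy)-4-oxo-4H-chromen-2-yl]-1,2-phenylene bis(sulfate) | O=c1c(OCc2ccccc2)c(-c2ccc(OS(=O)(=O)[O-])c(OS(=O)(=O)[O-])c2)oc2cc(OCc3ccccc3)cc(OCc3ccccc3)c12.c1cc[nH+]cc1.c1cc[nH+]cc1 | intermediate
22 | disodium 4-[3,5,7-tris(benzyloxy)-4-oxo-4H-chromen-2-yl]-1,2-phenylene bis(sulfate) | O=c1c(OCc2ccccc2)c(-c2ccc(OS(=O)(=O)[O-])c(OS(=O)(=O)[O-])c2)oc2cc(OCc3ccccc3)cc(OCc3ccccc3)c12.[Na+].[Na+] | intermediate
23 | disodium 4-(3,5,7-trihydroxy-4-oxo-4H-chromen-2-yl)-1,2-phenylene bis(sulfate) | O=c1c(O)c(-c2ccc(OS(=O)(=O)[O-])c(OS(=O)(=O)[O-])c2)oc2cc(O)cc(O)c12.[Na+].[Na+] | intermediate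
24 | 4-(3,5,7-trihydroxy-4-oxo-4H-chromen-2-yl)-1,2-phenylene bis(hydrogen sulfate) (quercetin 3',4'-bis-sulfate) | O=c1c(O)c(-c2ccc(OS(=O)(=O)O)c(OS(=O)(=O)O)c2)oc2cc(O)cc(O)c12 | target

**Step count and risks**

Total steps: 12. Longest linear sequence: 9 steps (steps 4 to 12, from 3,4-dihydroxybenzaldehyde 9); the aryne branch (steps 1 to 3) joins at step 9.

Steps most likely to fail:

1. Step 9. The aryl anion may be protonated before acyl transfer, so the sequence stops at the aryl ester, or the phenoxide may fail to displace chloride at the electron-rich, tetrasubstituted β-carbon. The fallback uses known chemistry, sets out from aldehyde 10 and aryne precursor 8, and returns at 19. Corey–Fuchs olefination of 10 (CBr4, PPh3) would give 5-(2,2-dibromovinyl)-2,2-diphenyl-1,3-benzodioxole F1. n-BuLi would convert this into the lithium acetylide F2, and CO2 followed by mild acid would give 3-(2,2-diphenyl-1,3-benzodioxol-5-yl)prop-2-ynoic acid F3. Coupling of F3 with 8 under the same CsF/THF conditions, the established one-pot flavone synthesis from aryl propiolic acids and arynes, would give 5,7-bis(benzyloxy)-2-(2,2-diphenyl-1,3-benzodioxol-5-yl)-4H-chromen-4-one F4 with the same regiochemistry. Dimethyldioxirane in acetone would epoxidise C2=C3 to the flavone 2,3-epoxide F5, which catalytic p-TsOH opens to 5,7-bis(benzyloxy)-2-(2,2-diphenyl-1,3-benzodioxol-5-yl)-3-hydroxy-4H-chromen-4-one F6. Benzylation (BnBr, K2CO3, DMF) then delivers 19.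

2. Step 7. O-activation of the hindered, weakly enolised α-alkoxy β-keto ester may be incomplete, or chloride may not add to the donor-substituted carbon of the enol phosphonium salt, returning 14. The fallback sets out from aldol 13 and returns at 15. Mesylation (MsCl, Et3N) would give methyl 2-(benzyloxy)-3-(2,2-diphenyl-1,3-benzodioxol-5-yl)-3-(methylsulfonyloxy)propanoate F7, and DBU-induced elimination would give methyl (Z)-2-(benzyloxy)-3-(2,2-diphenyl-1,3-benzodioxol-5-yl)acrylate F8. Electrophilic chlorination of this enol ether at its β-carbon with N-chlorosuccinimide, followed by loss of the β-proton (Et3N), installs the vinylic chloride and gives 15.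

3. Step 11. The second sulfation, next to a sulfate anion, may stall at the mono-sulfates, and the mixture of polar salts would resist separation. The fallback sets out from catechol 20 and returns at 24. Sulfuryl transfer with 2,2,2-trichloroethyl chlorosulfate (Et3N, DMAP, THF) would give the neutral, silica-stable 4-[3,5,7-tris(benzyloxy)-4-oxo-4H-chromen-2-yl]-1,2-phenylene bis(2,2,2-trichloroethyl) bis(sulfate) F9. Pd/C with HCO2NH4 in MeOH would then cleave both trichloroethyl groups and all three benzyl ethers in one reductive operation, giving diammonium 4-(3,5,7-trihydroxy-4-oxo-4H-chromen-2-yl)-1,2-phenylene bis(sulfate) F10. Cold aqueous HCl and Sephadex LH-20 would release 24.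

Further compounds
F1 | step 9 | 5-(2,2-dibromovinyl)-2,2-diphenyl-1,3-benzodioxole | BrC(Br)=Cc1ccc2OC(c3ccccc3)(c3ccccc3)Oc2c1
F2 | step 9 | lithium [(2,2-diphenyl-1,3-benzodioxol-5-yl)ethynide] | [Li]C#Cc1ccc2OC(c3ccccc3)(c3ccccc3)Oc2c1
F3 | step 9 | 3-(2,2-diphenyl-1,3-benzodioxol-5-yl)prop-2-ynoic acid | OC(=O)C#Cc1ccc2OC(c3ccccc3)(c3ccccc3)Oc2c1
F4 | step 9 | 5,7-bis(benzyloxy)-2-(2,2-diphenyl-1,3-benzodioxol-5-yl)-4H-chromen-4-one | O=c1cc(-c2ccc3OC(c4ccccc4)(c4ccccc4)Oc3c2)oc2cc(OCc3ccccc3)cc(OCc3ccccc3)c12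
F5 | step 9 | 2,3-epoxide of F4 (racemic, cis-fused) | O=C1C2OC2(c2ccc3OC(c4ccccc4)(c4ccccc4)Oc3c2)Oc2cc(OCc3ccccc3)cc(OCc3ccccc3)c12
F6 | step 9 | 5,7-bis(benzyloxy)-2-(2,2-diphenyl-1,3-benzodioxol-5-yl)-3-hydroxy-4H-chromen-4-one | O=c1c(O)c(-c2ccc3OC(c4ccccc4)(c4ccccc4)Oc3c2)oc2cc(OCc3ccccc3)cc(OCc3ccccc3)c12
F7 | step 7 | methyl 2-(benzyloxy)-3-(2,2-diphenyl-1,3-benzodioxol-5-yl)-3-(methylsulfonyloxy)propanoate (diastereomer mixture, racemic) | COC(=O)C(OCc1ccccc1)C(OS(C)(=O)=O)c1ccc2OC(c3ccccc3)(c3ccccc3)Oc2c1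
F8 | step 7 | methyl (Z)-2-(benzyloxy)-3-(2,2-diphenyl-1,3-benzodioxol-5-yl)acrylate | COC(=O)/C(OCc1ccccc1)=C/c1ccc2OC(c3ccccc3)(c3ccccc3)Oc2c1
F9 | step 11 | 4-[3,5,7-tris(benzyloxy)-4-oxo-4H-chromen-2-yl]-1,2-phenylene bis(2,2,2-trichloroethyl) bis(sulfate) | O=c1c(OCc2ccccc2)c(-c2ccc(OS(=O)(=O)OCC(Cl)(Cl)Cl)c(OS(=O)(=O)OCC(Cl)(Cl)Cl)c2)oc2cc(OCc3ccccc3)cc(OCc3ccccc3)c12
F10 | step 11 | diammonium 4-(3,5,7-trihydroxy-4-oxo-4H-chromen-2-yl)-1,2-phenylene bis(sulfate) | O=c1c(O)c(-c2ccc(OS(=O)(=O)[O-])c(OS(=O)(=O)[O-])c2)oc2cc(O)cc(O)c12.[NH4+].[NH4+]
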